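The trap in a percent-per-hour slope is to read it as one rate when it is the sum of two delays.

| setting | Friday's | Thursday's | Sunday's | epsilon | zeta | theta | gamma | delta | eta |
|---|---|---|---|---|---|---|---|---|---|
| starting material | 0.0078 M | 0.030 M | 0.050 M | 0.050 M | 0.050 M | 0.012 M | 0.050 M | 0.012 M | 0.012 M |
| second substrate | 0.50 equiv | 0.50 equiv | 0.89 equiv | 2.00 equiv | 0.500 equiv | 0.500 equiv | 0.250 equiv | 2.00 equiv | 0.250 equiv |
| free catalyst | 10 mol% | 10 mol% | 10 mol% | 10 mol% | 10 mol% | 10 mol% | 10 mol% | 10 mol% | 10 mol% |
| remark | run made earlier | run made earlier | run made earlier |  |  |  |  |  |  |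
| time |  |  |  | 10 h | 10 h | 10 h | 10 h | 10 h | 10 h |

- Friday's (time / h: target / %, starting material / %): 0.417: 3, 102; 1.33: 1, 97; 2.50: 4, 92; 4.00: 9, 92; 5.00: 8, 87
- Thursday's (time / h: target / %, starting material / %): 0.417: 4, 97; 1.33: 8, 90; 2.50: 18, 82; 4.00: 22, 78; 5.00: 22, 72
- Sunday's (time / h: target / %, starting material / %): 1.00: 7, 88; 2.00: 13, 83; 3.00: 16, 84; 4.00: 22, 73; 5.00: 25, 69

(standard deviation of a reading: 2 percentage points)

- what was read earlier has a scatter of 2 percentage points, one standard deviation
- steps thought possible: starting material + free catalyst <-> catalyst intermediate A; catalyst intermediate A -> free catalyst + target; second substrate + free catalyst <-> catalyst intermediate B; catalyst intermediate B -> free catalyst + second product; starting material + catalyst intermediate B -> spent catalyst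

- all flasks from highest to lowest amount of target, in percent of the starting material charged, at 10 h (epsilon / zeta / theta / gamma / delta / eta)
- the amount of target, in percent of the starting material charged of the flask you put first, at 10 h
- the amount of target, in percent of the starting material charged of the flask you put last, at 10 h

Take from each run the time it would need to finish its charge at the pace of its last reading: Friday's 62.5 h, Sunday's 20.0 h. I split that time in two. Catalyst is charged in proportion to starting material, so the bare time, turnover with no second substrate about, should shrink as concentration rises. The parked time, catalyst held by second substrate, should grow with the equivalents. These two runs then give, as readings with their scatter, 12.6 h parked per equivalent and 8.77 h bare at 0.050 M. Thursday's run, unused so far, reads 22.7 h against 20.9 h reckoned.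

Carry parked time divided by bare time, the brake, which for gamma is 0.360. Hours cancel in it.

You then let the starting material decay over the sum of the two times. My reckoning puts gamma first, its 11.9 h being the shortest sum, at 56.8 %, and delta last at 14.9 %. Epsilon reckons at 25.5 %, but I trust that little, since its brake of 2.88 is higher than Sunday's 1.28.

The forecast gave gamma > zeta > eta > theta > epsilon > delta, with 55 % and 18 % at the ends, holding that “second substrate ties up catalyst”.

The flasks gave gamma > zeta > eta > theta > delta > epsilon, with gamma at 63.4 %, delta at 17.9 % and epsilon at 15.9 %.

    starting material + free catalyst ⇌ catalyst intermediate A (K = 22.0 M⁻¹, k = 0.00958 M⁻¹ s⁻¹)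
    catalyst intermediate A → free catalyst + target (k = 0.00448 s⁻¹)
    second substrate + free catalyst ⇌ catalyst intermediate B (K = 11000 M⁻¹, k = 0.0144 M⁻¹ s⁻¹)
    catalyst intermediate B → free catalyst + second product (k = 4.59 × 10⁻⁴ s⁻¹)
    starting material + catalyst intermediate B → spent catalyst (k = 0.00226 M⁻¹ s⁻¹)

In gamma 18 % of the second substrate is left at 10.0 h, which takes the brake from 0.360 to 0.0648, and free catalyst then goes forward to starting material at 5.0 to one against second substrate, each step's forward rate alone. Epsilon, with 74 % left, still has a brake of 2.13, and there 89.7 % of the catalyst is spent with target at 15.9 %.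

The runs are simulated from invented constants; noise was put on by code.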